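## Structural features

The target is an acyclic 8-O-4' neolignan. A three-carbon chain C7–C8–C9 carries ring A (3,4,5-trimethoxyphenyl) on C7 and is joined through the C8 oxygen to C4' of ring B, a 2-methoxyphenyl ring with a 3-hydroxypropyl chain para to the ether oxygen. The two benzene rings are the only rings, so all stereocontrol has to come from acyclic stereoselection. The only stereocentres are the neighbours C7 (S, secondary benzylic alcohol) and C8 (R, secondary alkyl aryl ether). In the zigzag through C1–C7–C8–C9 the two oxygens are anti, which is the erythro series. The fragile points are the benzylic C7–OH on an electron-rich ring (ionisation, elimination or epimerisation under acid, hydrogenolysis) and the beta-aryloxy alcohol array, which can fragment by retro-aldol reaction whenever C9 is a carbonyl group. The difficulty is twofold: two adjacent oxygenated centres must be set anti with absolute control, and the C8–O–aryl bond should not have to be made by substitution at a secondary carbon. The key step exploits the fact that C9 is a methyl group next to the aryloxy-bearing C8. Carried as a thioester carbonyl, C9 turns C8 into the alpha carbon of an aryloxyacetate whose O–aryl bond was made at a primary carbon, and one aldol addition to the non-enolisable ring A aldehyde then forms C7–C8 and both stereocentres.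

## Logic of the disconnections

14 ⇒ 12. The C–O bond at the terminus of the ring B side chain is removed and the chain is taken back to an allyl group. A free or protected hydroxypropyl group would have to be carried through enolisation, two hydride steps and a sulfonylation, whereas a terminal alkene is inert to all of them and is already present in 4. This saves a protecting group and its two steps. The demand is an anti-Markovnikov hydroboration (through 13) that tolerates a free benzylic hydroxyl.

12 ⇒ 10 (through 11). One C9–H bond is traced back to a C9–O bond, first as the sulfonate 11 and then as the primary alcohol of 10. This gives C9 a functional handle and makes C7 and C9 a 1,3-diol, the reduced form of an aldol. The demand is that sulfonylation distinguishes the primary from the secondary benzylic hydroxyl, and that hydride reaches C9 before the C7 oxygen can displace the sulfonate.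

10 ⇒ 9. The remaining two C9–H bonds are traced back to the thioester carbonyl. C8 thereby becomes an enolisable alpha carbon, and the 1,3-dioxygen pattern becomes a beta-hydroxy acyl unit. The demand is a reduction fast and mild enough that the C7 alkoxide does not undergo retro-aldol cleavage and C8 does not epimerise.

9 ⇒ 5 + 6 (through 8 and 7). The C7–C8 bond is cut. This is the only carbon–carbon bond between the two halves, and cutting it removes both stereocentres at once, leaving an achiral thioacetate and an aromatic aldehyde without alpha hydrogens. The demand is an enolate of defined geometry reacting through a closed transition state (for anti) on a boron atom with chiral ligands (for the absolute sense).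

5 ⇒ 3 + 4. The bond between the ring B oxygen and C8 is cut. At this stage C8 is a primary, carbonyl-activated carbon, so the ether that is secondary and hindered in 14 is made by the easiest possible O-alkylation. The demand is only that the phenoxide attacks carbon and not the thioester carbonyl.

3 ⇒ 1 + 2. The sulfur–acyl bond is cut, giving two bulk chemicals. The demand is acylation of the thiol at the acid bromide in preference to alkylation at the CH2Br carbon.

## Other disconnections considered

Alternative 1: The cut is the aryl ether bond between the C8 oxygen and C4' of ring B.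
- Forward step: the potassium alkoxide made with KN(SiMe3)2 from (1S,2R)-1-(methoxymethoxy)-1-(3,4,5-trimethoxyphenyl)propan-2-ol A1 would attack 4-fluoro-3-methoxybenzaldehyde A2 at the fluorine-bearing carbon. This is an addition–elimination in which the para formyl group stabilises the anionic sigma complex. The product would be 3-methoxy-4-{[(1S,2R)-1-(methoxymethoxy)-1-(3,4,5-trimethoxyphenyl)propan-2-yl]oxy}benzaldehyde A3.
- In favour: the C8–O bond of A1 is never broken, so both centres are fixed before the coupling and cannot be scrambled by it. The halves are joined late, and no alpha-aryloxy carbonyl compound that could epimerise at C8 ever appears.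
- Against: the best catalytic entry to 1-aryl-1,2-diols, dihydroxylation of an (E)-alkene, gives the threo series, so reaching erythro A1 needs an inversion or a different construction. The two secondary hydroxyls must also be told apart to protect only C7. The alkoxide of A1 is secondary and hindered, A2 carries a deactivating ortho methoxy group, and the aldehyde is itself open to alkoxide attack. After the coupling the formyl group of A3 still needs a two-carbon extension (olefination, C=C hydrogenation, ester reduction). The acetal must finally be removed with acid at a benzylic centre that ionises easily.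
- Comparison on structure: Alternative 1 makes the hardest bond of the molecule in its key step, whereas the chosen plan makes that bond at a primary carbon before any stereocentre exists.
- Comparison on mechanism: the substitution plays no stereochemical role, whereas the aldol creates both centres in one closed transition state.
- Comparison on step economy: roughly ten operations are expected against seven.
- Equal or better: Alternative 1 is better in convergence and in the configurational safety of C8, which in the chosen plan sits alpha to a thioester for one step. It also needs no stoichiometric chiral reagent.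

Alternative 2: The cut is C8=C9. The C9 methyl is traced back to a methylene placed on the carbonyl carbon of an aryl ester, so the ether oxygen begins as an ester oxygen.
- Forward step: 4-{3-[(tert-butyldimethylsilyl)oxy]propyl}-2-methoxyphenyl (S)-2-[(tert-butyldimethylsilyl)oxy]-2-(3,4,5-trimethoxyphenyl)acetate A4 would be methylenated with Cp2Ti(CH2)(Cl)AlMe2. The titanium methylidene Cp2Ti=CH2 undergoes [2+2] addition to the ester C=O followed by cycloreversion. The product would be tert-butyl{(S)-2-{4-[3-(tert-butyldimethylsilyloxy)propyl]-2-methoxyphenoxy}-1-(3,4,5-trimethoxyphenyl)allyloxy}dimethylsilane A5. Hydrogenation of the enol ether double bond of A5 would then have to create C8, and the silyl groups would be removed.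
- In favour: the hindered C8–O–aryl link comes from a simple phenol acylation. The titanium reagent is not basic, so the alpha centre of A4 should survive the key step. The side chain is carried at its final oxidation level, and only one stereocentre has to be introduced by asymmetric synthesis.
- Against: C8 would arise in a later hydrogenation of a 1,1-disubstituted enol ether, for which no dependable model predicts erythro over threo. The C7–O bond of A5 is both allylic and benzylic and therefore exposed to hydrogenolysis. Aryl arylacetates such as A4 are strongly C–H acidic, so ester formation threatens the only stereocentre present. The enantiopure trimethoxymandelic acid is not a stock compound.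
- Comparison on structure: the chosen plan sets both centres together, whereas Alternative 2 sets them in two separate events, the second of them uncertain.
- Comparison on mechanism: a metathesis-type carbonyl olefination followed by heterogeneous hydrogen delivery stands against one organised aldol transition state.
- Comparison on step economy: with separate preparation of the acid and the silylated phenol, the count is expected to exceed seven.
- Equal or better: the ether oxygen is attached as easily as in the chosen plan (acylation against alkylation, equal). Alternative 2 is better in needing neither a thiol nor a stoichiometric chiral borane, and no late hydroboration.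

Alternative 3: The cut is the C1–C7 bond between ring A and the carbinol carbon.
- Forward step: (3,4,5-trimethoxyphenyl)titanium triisopropoxide A7, made from the aryl Grignard reagent and ClTi(OCHMe2)3, would add to (R)-2-(4-allyl-2-methoxyphenoxy)propanal A6. The addition goes through an open, non-chelated transition state in which the aryloxy group lies anti to the incoming nucleophile (polar Felkin–Anh). The product would be (1S,2R)-2-(4-allyl-2-methoxyphenoxy)-1-(3,4,5-trimethoxyphenyl)propan-1-ol A8, which is the same compound as 12.
- In favour: A6 should be available from a lactate ester of the chiral pool and 4 by Mitsunobu inversion and partial reduction. C8 then costs nothing, and the aryloxy group is a poor chelator, which favours the wanted non-chelation pathway.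
- Against: A6 is an enolisable alpha-aryloxy aldehyde and can racemise during its formation and under the organometallic reagent. The C7 centre depends on substrate control in which only a methyl group and a hydrogen differentiate the two faces, so a separable but real amount of the threo isomer must be expected. Enantiomeric purity is then only as good as the handling of A6.
- Comparison on structure: both plans reach 12 and finish identically.
- Comparison on mechanism: open-chain 1,2-induction from one existing centre stands against reagent control of two new centres in a closed chair.
- Comparison on step economy: Alternative 3 is better, with about four operations to A8 against six to 12.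
- Equal or better: Alternative 3 is also better in reagent cost, since it needs no chiral reagent at all. The chosen plan is preferred because it does not pass through a configurationally labile aldehyde and does not rest on a small steric bias for C7.

Key step: step 3

Remarks and assumptions
- Locants: C7 is the benzylic carbinol carbon, C8 the aryloxy carbon, C9 the methyl carbon, ring A the trimethoxyphenyl ring and ring B the 2-methoxyphenoxy ring.
- Structure check: the anti adduct (2S,3S) and the target (7S,8R) have the same arrangement in space. The letter at C8 changes only because C(=O)S outranks C7 in the CIP ranking while CH2OH and CH3 do not. Anti in the zigzag equals erythro in the Fischer sense, and no structure needed correction.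
- Assumed reagent sense: the bromoborane enantiomer built from (−)-menthone, with (1S,2S,5R) ligands, is taken to send the enolate to the Re face of 6. If MTPA ester analysis of 9 from a first small-scale run indicates the opposite sense, the mirror-image reagent from (+)-menthone is used and nothing else changes.
- The bromoborane is not sold as such. It is made beforehand from menthone by the established sequence (Wittig methylenation, hydroboration with BH2Br·SMe2, crystallisation) and is treated as a reagent outside the step count.
- Precursor design: 5 is kept as the S-tert-butyl thioester (the thioester type that gives the trans enol borinate) with the side chain as an unprotected allyl group, so no protecting group is used anywhere in the route.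

## Steps

Step 1
Reactants: 1 2-methylpropane-2-thiol; 2 bromoacetyl bromide
Product: 3 S-tert-butyl 2-bromoethanethioate
Conditions: pyridine (1.0 equiv), Et2O, −10 → 0 °C
Reagents that add atoms: none
Why: Acyl substitution (S-acylation): the acid bromide carbonyl is far more electrophilic than the CH2Br carbon, so a hindered thiol with a weak base at low temperature should be acylated rather than alkylated; pyridinium bromide precipitates from ether and takes the base out of play.

Step 2
Reactants: 3 S-tert-butyl 2-bromoethanethioate; 4 eugenol
Product: 5 S-tert-butyl 2-(4-allyl-2-methoxyphenoxy)ethanethioate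
Conditions: K2CO3 (1.5 equiv), acetone, rt → 40 °C
Reagents that add atoms: none
Why: Williamson ether synthesis: the potassium phenoxide of 4 displaces bromide by SN2 at the carbonyl-activated primary carbon of 3, which should be much faster than attack at the hindered tert-butyl thioester carbonyl; carbonate in acetone is too weak to move the allyl double bond into conjugation.

Step 3
Reactants: 5 S-tert-butyl 2-(4-allyl-2-methoxyphenoxy)ethanethioate; 6 3,4,5-trimethoxybenzaldehyde
Product: 9 S-tert-butyl (2S,3S)-2-(4-allyl-2-methoxyphenoxy)-3-hydroxy-3-(3,4,5-trimethoxyphenyl)propanethioate, via enol borinate 7 (not isolated), via boron aldolate 8 (not isolated)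
Conditions: bis{[(1S,2S,5R)-2-isopropyl-5-methylcyclohexyl]methyl}bromoborane (1.4 equiv), Et3N (1.6 equiv), CH2Cl2/Et2O, −78 → 0 °C; then 6, −78 → −20 °C; pH 7 buffer, MeOH, 30% H2O2, 0 °C
Reagents that add atoms: none
Why: This is a boron-mediated anti glycolate aldol addition of the known kind in which alpha-oxygenated S-tert-butyl thioacetates are enolised by a chiral dialkylbromoborane and a tertiary amine. The bromoborane binds the thioester carbonyl of 5, Et3N removes an alpha proton, and the bulky S-tert-butyl group and boron ligands should give enol borinate 7 with the aryloxy group trans to the O–B bond. Aldehyde 6 then coordinates to boron and the C7–C8 bond forms through a closed six-membered chair with the trimethoxyphenyl group equatorial, giving aldolate 8; no ring of the product is closed. The trans enolate geometry translates into the 2,3-anti relation, so the configuration of C8 relative to C7 is fixed by the transition-state geometry. The absolute sense at both new centres (2S at C8, 3S at C7) is controlled by the reagent: the cyclohexylmethyl ligands disfavour one of the two diastereomeric chairs, so that the Re face of the aldehyde is attacked. Aldehyde 6 has no alpha hydrogen and can neither enolise nor self-condense, and the short B–O bonds make the transition state tight enough for the ligands to be felt. The step needs anti over syn and one enolate face over the other, which the S-tert-butyl thioester and the ligand set are there to secure. Buffered oxidative work-up cleaves the B–O and B–C bonds without epimerising the alpha-aryloxy thioester and leaves the allyl group alone.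

Step 4
Reactants: 9 S-tert-butyl (2S,3S)-2-(4-allyl-2-methoxyphenoxy)-3-hydroxy-3-(3,4,5-trimethoxyphenyl)propanethioate
Product: 10 (1S,2R)-2-(4-allyl-2-methoxyphenoxy)-1-(3,4,5-trimethoxyphenyl)propane-1,3-diol
Conditions: LiAlH4 (2.5 equiv), THF, −20 → 0 °C; aq. NaOH work-up, bleach trap for the thiol
Reagents that add atoms: none
Why: Hydride reduction of a thioester to the primary alcohol: the thioester is more electrophilic than an oxoester, so LiAlH4 acts at low temperature and should outrun retro-aldol cleavage of the C7 alkoxide and epimerisation at C8; the isolated alkene and both stereocentres are untouched.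

Step 5
Reactants: 10 (1S,2R)-2-(4-allyl-2-methoxyphenoxy)-1-(3,4,5-trimethoxyphenyl)propane-1,3-diol
Product: 11 (2R,3S)-2-(4-allyl-2-methoxyphenoxy)-3-hydroxy-3-(3,4,5-trimethoxyphenyl)propyl 4-methylbenzenesulfonate
Conditions: TsCl (1.1 equiv), pyridine, CH2Cl2, 0 °C
Reagents that add atoms: 4-methylbenzenesulfonyl chloride, Cc1ccc(cc1)S(Cl)(=O)=O
Why: Chemoselective sulfonylation: the unhindered primary hydroxyl should react with TsCl/pyridine at 0 °C well ahead of the secondary benzylic hydroxyl, which is flanked by ring A and the aryloxy-bearing carbon; a small excess of reagent keeps the secondary position free.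

Step 6
Reactants: 11 (2R,3S)-2-(4-allyl-2-methoxyphenoxy)-3-hydroxy-3-(3,4,5-trimethoxyphenyl)propyl 4-methylbenzenesulfonate
Product: 12 (1S,2R)-2-(4-allyl-2-methoxyphenoxy)-1-(3,4,5-trimethoxyphenyl)propan-1-ol
Conditions: LiEt3BH (3.5 equiv), THF, 0 °C → rt; H2O quench
Reagents that add atoms: none
Why: SN2 displacement of a primary sulfonate by hydride (reductive deoxygenation): LiEt3BH is a strongly nucleophilic hydride donor that reduces primary tosylates at or below room temperature; the first equivalent turns the C7 hydroxyl into a lithium alkoxide–triethylborane complex of low nucleophilicity, which should suppress ring closure onto C9, and no bond to C7 or C8 is broken.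

Step 7
Reactants: 12 (1S,2R)-2-(4-allyl-2-methoxyphenoxy)-1-(3,4,5-trimethoxyphenyl)propan-1-ol
Product: 14 (1S,2R)-2-[4-(3-hydroxypropyl)-2-methoxyphenoxy]-1-(3,4,5-trimethoxyphenyl)propan-1-ol, via alkyl-9-BBN adduct 13 (not isolated)
Conditions: 9-BBN (9-borabicyclo[3.3.1]nonane, 3 equiv), THF, 0 °C → rt; then 3 M NaOH, 30% H2O2, 0 °C → rt
Reagents that add atoms: hydrogen peroxide, OO
Why: Hydroboration–oxidation: 9-BBN places boron on the terminal carbon of the allyl group (anti-Markovnikov), the excess covers the free hydroxyl, and alkaline H2O2 replaces boron by oxygen; no stereocentre is created or touched.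

## Compound list

1 | 2-methylpropane-2-thiol | CC(C)(C)S | starting material
2 | bromoacetyl bromide | BrCC(Br)=O | starting material
3 | S-tert-butyl 2-bromoethanethioate | CC(C)(C)SC(=O)CBr | intermediate
4 | eugenol (4-allyl-2-methoxyphenol) | COc1cc(CC=C)ccc1O | starting material
5 | S-tert-butyl 2-(4-allyl-2-methoxyphenoxy)ethanethioate | CC(C)(C)SC(=O)COc1ccc(CC=C)cc1OC | intermediate
6 | 3,4,5-trimethoxybenzaldehyde | COc1cc(C=O)cc(OC)c1OC | starting material
7 | (Z)-2-(4-allyl-2-methoxyphenoxy)-1-(tert-butylsulfanyl)ethenyl bis{[(1S,2S,5R)-2-isopropyl-5-methylcyclohexyl]methyl}borinate (aryloxy trans to O–B) | CC(C)(C)S/C(OB(C[C@H]1C[C@H](C)CC[C@H]1C(C)C)C[C@H]1C[C@H](C)CC[C@H]1C(C)C)=C\Oc1ccc(CC=C)cc1OC | intermediate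
8 | S-tert-butyl (2S,3S)-2-(4-allyl-2-methoxyphenoxy)-3-{[bis({[(1S,2S,5R)-2-isopropyl-5-methylcyclohexyl]methyl})boranyl]oxy}-3-(3,4,5-trimethoxyphenyl)propanethioate | COc1cc(CC=C)ccc1O[C@H](C(=O)SC(C)(C)C)[C@@H](OB(C[C@H]1C[C@H](C)CC[C@H]1C(C)C)C[C@H]1C[C@H](C)CC[C@H]1C(C)C)c1cc(OC)c(OC)c(OC)c1 | intermediate
9 | S-tert-butyl (2S,3S)-2-(4-allyl-2-methoxyphenoxy)-3-hydroxy-3-(3,4,5-trimethoxyphenyl)propanethioate | COc1cc(CC=C)ccc1O[C@H](C(=O)SC(C)(C)C)[C@@H](O)c1cc(OC)c(OC)c(OC)c1 | intermediate
10 | (1S,2R)-2-(4-allyl-2-methoxyphenoxy)-1-(3,4,5-trimethoxyphenyl)propane-1,3-diol | COc1cc(CC=C)ccc1O[C@H](CO)[C@@H](O)c1cc(OC)c(OC)c(OC)c1 | intermediate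
11 | (2R,3S)-2-(4-allyl-2-methoxyphenoxy)-3-hydroxy-3-(3,4,5-trimethoxyphenyl)propyl 4-methylbenzenesulfonate | COc1cc(CC=C)ccc1O[C@H](COS(=O)(=O)c1ccc(C)cc1)[C@@H](O)c1cc(OC)c(OC)c(OC)c1 | intermediate
12 | (1S,2R)-2-(4-allyl-2-methoxyphenoxy)-1-(3,4,5-trimethoxyphenyl)propan-1-ol | COc1cc(CC=C)ccc1O[C@H](C)[C@@H](O)c1cc(OC)c(OC)c(OC)c1 | intermediate
13 | 9-{3-[4-({(1S,2R)-1-hydroxy-1-(3,4,5-trimethoxyphenyl)propan-2-yl}oxy)-3-methoxyphenyl]propyl}-9-borabicyclo[3.3.1]nonane | COc1cc(CCCB2C3CCCC2CCC3)ccc1O[C@H](C)[C@@H](O)c1cc(OC)c(OC)c(OC)c1 | intermediate
14 | (1S,2R)-2-[4-(3-hydroxypropyl)-2-methoxyphenoxy]-1-(3,4,5-trimethoxyphenyl)propan-1-ol | COc1cc(CCCO)ccc1O[C@H](C)[C@@H](O)c1cc(OC)c(OC)c(OC)c1 | target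

## Step count and risk

Total step count: 7. Longest linear sequence: 7 steps (steps 1 to 7, counted from 1 and 2; 6 steps from 4).

Least certain steps

Step 3 (key step).
- What may go wrong: the boron ligands may discriminate the enolate faces insufficiently for this particular aryloxy enolate. The enolate geometry may also leak, through chelation of boron by the aryloxy and ortho-methoxy oxygens or through a competing boat transition state, and erode the anti preference. A lesser concern is Lewis-acid demethylation of methoxy groups by the bromoborane if enolisation is slow. The sense of induction itself rests on the assumption stated before the steps.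
- Fallback (chiral pool and chelation-controlled reduction; sets out from 4 and comes back at 12): Mitsunobu etherification of 4 with ethyl (S)-lactate (PPh3, diisopropyl azodicarboxylate, THF) should give, with inversion, ethyl (R)-2-(4-allyl-2-methoxyphenoxy)propanoate F1. MeNH(OMe)·HCl with i-PrMgCl converts it into (R)-2-(4-allyl-2-methoxyphenoxy)-N-methoxy-N-methylpropanamide F2. (3,4,5-Trimethoxyphenyl)magnesium bromide F3, made from 5-bromo-1,2,3-trimethoxybenzene and magnesium, adds once to give (R)-2-(4-allyl-2-methoxyphenoxy)-1-(3,4,5-trimethoxyphenyl)propan-1-one F4. Reduction with Zn(BH4)2 in Et2O at low temperature should then give the erythro alcohol 12. It proceeds through a zinc chelate between the carbonyl oxygen and the aryloxy and methoxy oxygens, with hydride entering past the C8 hydrogen. The route continues with step 7.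

Step 6.
- What may go wrong: the C7 alkoxide may compete with the external hydride. The possible processes are four-membered ring closure onto C9, Grob-type fragmentation across C7–C8, and hydride attack at sulfur, which only regenerates the diol.
- Fallback (the hydroxyl is taken out of play; sets out from 11 and comes back at 12): silylation of 11 with t-BuMe2SiOTf and 2,6-lutidine gives (2R,3S)-2-(4-allyl-2-methoxyphenoxy)-3-[(tert-butyldimethylsilyl)oxy]-3-(3,4,5-trimethoxyphenyl)propyl 4-methylbenzenesulfonate F5. LiEt3BH then reduces the sulfonate to tert-butyl{[(1S,2R)-2-(4-allyl-2-methoxyphenoxy)-1-(3,4,5-trimethoxyphenyl)propyl]oxy}dimethylsilane F6. Bu4NF in THF returns 12.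

Step 5.
- What may go wrong: discrimination between the two hydroxyls may be incomplete, with sulfonylation at C7 or at both oxygens. An activated benzylic sulfonate on the electron-rich ring A would then be lost by ionisation or elimination.
- Fallback (the oxygens are differentiated before C9 is reduced; sets out from 9 and comes back at 12): silylation of 9 with t-BuMe2SiOTf and 2,6-lutidine gives S-tert-butyl (2S,3S)-2-(4-allyl-2-methoxyphenoxy)-3-[(tert-butyldimethylsilyl)oxy]-3-(3,4,5-trimethoxyphenyl)propanethioate F7. LiAlH4 reduction gives (2R,3S)-2-(4-allyl-2-methoxyphenoxy)-3-[(tert-butyldimethylsilyl)oxy]-3-(3,4,5-trimethoxyphenyl)propan-1-ol F8. Its only free hydroxyl is sulfonylated with TsCl/pyridine to the silyl ether tosylate F5 named under step 6. Reduction to F6 and desilylation to 12 follow as described there.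

Step 2.
- What may go wrong: acyl transfer, in which the phenoxide attacks the thioester carbonyl of 3 instead of the CH2Br carbon and the released thiolate then consumes more 3. Decomposition of the lachrymatory bromide 3 on storage is a further nuisance.
- Fallback (ether first, thioester second; sets out from 4 and comes back at 5, with step 1 no longer needed): 4 with ClCH2CO2H in aqueous NaOH at reflux, then acidification, gives (4-allyl-2-methoxyphenoxy)acetic acid F9. Carbodiimide coupling with 1 (dicyclohexylcarbodiimide, catalytic 4-(dimethylamino)pyridine, CH2Cl2) gives 5.

## Further compounds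

F1 | step 3 | ethyl (R)-2-(4-allyl-2-methoxyphenoxy)propanoate | COc1cc(CC=C)ccc1O[C@H](C)C(=O)OCC
F2 | step 3 | (R)-2-(4-allyl-2-methoxyphenoxy)-N-methoxy-N-methylpropanamide | COc1cc(CC=C)ccc1O[C@H](C)C(=O)N(C)OC
F3 | step 3 | (3,4,5-trimethoxyphenyl)magnesium bromide | COc1cc([Mg]Br)cc(OC)c1OC
F4 | step 3 | (R)-2-(4-allyl-2-methoxyphenoxy)-1-(3,4,5-trimethoxyphenyl)propan-1-one | COc1cc(CC=C)ccc1O[C@H](C)C(=O)c1cc(OC)c(OC)c(OC)c1
F5 | step 6 | (2R,3S)-2-(4-allyl-2-methoxyphenoxy)-3-[(tert-butyldimethylsilyl)oxy]-3-(3,4,5-trimethoxyphenyl)propyl 4-methylbenzenesulfonate | COc1cc(CC=C)ccc1O[C@H](COS(=O)(=O)c1ccc(C)cc1)[C@@H](O[Si](C)(C)C(C)(C)C)c1cc(OC)c(OC)c(OC)c1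
F6 | step 6 | tert-butyl{[(1S,2R)-2-(4-allyl-2-methoxyphenoxy)-1-(3,4,5-trimethoxyphenyl)propyl]oxy}dimethylsilane | COc1cc(CC=C)ccc1O[C@H](C)[C@@H](O[Si](C)(C)C(C)(C)C)c1cc(OC)c(OC)c(OC)c1
F7 | step 5 | S-tert-butyl (2S,3S)-2-(4-allyl-2-methoxyphenoxy)-3-[(tert-butyldimethylsilyl)oxy]-3-(3,4,5-trimethoxyphenyl)propanethioate | COc1cc(CC=C)ccc1O[C@H](C(=O)SC(C)(C)C)[C@@H](O[Si](C)(C)C(C)(C)C)c1cc(OC)c(OC)c(OC)c1
F8 | step 5 | (2R,3S)-2-(4-allyl-2-methoxyphenoxy)-3-[(tert-butyldimethylsilyl)oxy]-3-(3,4,5-trimethoxyphenyl)propan-1-ol | COc1cc(CC=C)ccc1O[C@H](CO)[C@@H](O[Si](C)(C)C(C)(C)C)c1cc(OC)c(OC)c(OC)c1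
F9 | step 2 | (4-allyl-2-methoxyphenoxy)acetic acid | COc1cc(CC=C)ccc1OCC(O)=O
A1 | alternative 1 | (1S,2R)-1-(methoxymethoxy)-1-(3,4,5-trimethoxyphenyl)propan-2-ol | O[C@H](C)[C@@H](OCOC)c1cc(OC)c(OC)c(OC)c1
A2 | alternative 1 | 4-fluoro-3-methoxybenzaldehyde | COc1cc(C=O)ccc1F
A3 | alternative 1 | 3-methoxy-4-{[(1S,2R)-1-(methoxymethoxy)-1-(3,4,5-trimethoxyphenyl)propan-2-yl]oxy}benzaldehyde | COc1cc(C=O)ccc1O[C@H](C)[C@@H](OCOC)c1cc(OC)c(OC)c(OC)c1
A4 | alternative 2 | 4-{3-[(tert-butyldimethylsilyl)oxy]propyl}-2-methoxyphenyl (S)-2-[(tert-butyldimethylsilyl)oxy]-2-(3,4,5-trimethoxyphenyl)acetate | COc1cc(CCCO[Si](C)(C)C(C)(C)C)ccc1OC(=O)[C@@H](O[Si](C)(C)C(C)(C)C)c1cc(OC)c(OC)c(OC)c1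
A5 | alternative 2 | tert-butyl{(S)-2-{4-[3-(tert-butyldimethylsilyloxy)propyl]-2-methoxyphenoxy}-1-(3,4,5-trimethoxyphenyl)allyloxy}dimethylsilane | COc1cc(CCCO[Si](C)(C)C(C)(C)C)ccc1OC(=C)[C@@H](O[Si](C)(C)C(C)(C)C)c1cc(OC)c(OC)c(OC)c1
A6 | alternative 3 | (R)-2-(4-allyl-2-methoxyphenoxy)propanal | COc1cc(CC=C)ccc1O[C@H](C)C=O
A7 | alternative 3 | (3,4,5-trimethoxyphenyl)titanium triisopropoxide | COc1cc([Ti](OC(C)C)(OC(C)C)OC(C)C)cc(OC)c1OC
A8 | alternative 3 | (1S,2R)-2-(4-allyl-2-methoxyphenoxy)-1-(3,4,5-trimethoxyphenyl)propan-1-ol | COc1cc(CC=C)ccc1O[C@H](C)[C@@H](O)c1cc(OC)c(OC)c(OC)c1
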